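**Retrosynthetic overview**
1. The last two operations are hydrogenolysis of four O-benzyl groups and, before it, oxidation of a C4 methyl ether to the C4 ketone. Neither touches C2.
2. The plan rests on ring C (O1, C2, C3, C4, C4a, C8a). It is the sum of a four-atom heterodiene O1=C8a–C4a=C4 (an ortho-quinone methide of ring A with OMe on C4) and the vinyl carbons C2=C3 of a ring B styrene. The oxygen at C4' is para to the vinyl group and makes C3 the nucleophilic end, so the cuts are O1–C2 and C3–C4.
3. The heterodiene is released from a ring A salicylaldehyde and trimethyl orthoformate. The dienophile is 3,4-bis(benzyloxy)styrene, made by Wittig methylenation of the aldehyde.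
4. The salicylaldehyde comes from a mirror-symmetric phenol whose para position holds the side chain, so ortho-formylation can give only the 6-alkyl pattern. The phenol is built from 4-bromo-2,6-difluorobenzaldehyde (F to OBn, CHO to the C5 chain, Br to OH).
5. Rings A and B are bought. Ring C is the only ring formed, in the cycloaddition.

Key step: step 8

Assumption: the sense of induction of the chiral acid in step 8 cannot be predicted with confidence. The acid is defined as the enantiomer that gives 2S, which is to be checked by correlation of 20 with the (2S)-flavanone series.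
Remark: flavonoid numbering is used (O1, C2–C4, C4a, C5–C8, C8a; ring B primed; side chain C1''–C3'').

Step 1
Reactants: 1 4-bromo-2,6-difluorobenzaldehyde
Product: 3 2,6-bis(benzyloxy)-4-bromobenzaldehyde, via monobenzyl ether 2 (not isolated)
Conditions: BnOH (2.3 equiv), NaH (2.3 equiv), THF, 0 °C; then 1, 0 °C to 60 °C
Reagents that add atoms: benzyl alcohol, OCc1ccccc1
Why: Twofold nucleophilic aromatic substitution (SNAr) should work because both fluorides are ortho to the formyl group, which stabilises the Meisenheimer adducts, and because fluoride leaves far faster than the para bromide, so a small excess of benzyloxide should stop at the diether.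

Step 2
Reactants: 3 2,6-bis(benzyloxy)-4-bromobenzaldehyde
Product: 4 methyl (2E)-3-[2,6-bis(benzyloxy)-4-bromophenyl]prop-2-enoate
Conditions: Ph3P=CHCO2Me (1.3 equiv), toluene, 100 °C
Reagents that add atoms: methyl (triphenylphosphoranylidene)acetate, COC(=O)C=P(c1ccccc1)(c1ccccc1)c1ccccc1
Why: Wittig olefination with a stabilised ylide works on 2,6-dialkoxybenzaldehydes and leaves the aryl bromide alone, and the E geometry it favours does not matter because the alkene is saturated next.

Step 3
Reactants: 4 methyl (2E)-3-[2,6-bis(benzyloxy)-4-bromophenyl]prop-2-enoate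
Product: 5 methyl 3-[2,6-bis(benzyloxy)-4-bromophenyl]propanoate
Conditions: H2 (4 atm), RhCl(PPh3)3 (5 mol %), toluene–EtOH 1:1, 50 °C
Reagents that add atoms: none
Why: Homogeneous hydrogenation with RhCl(PPh3)3 saturates a disubstituted alkene but, unlike Pd/C, neither cleaves aryl benzyl ethers nor removes an aryl bromide.

Step 4
Reactants: 5 methyl 3-[2,6-bis(benzyloxy)-4-bromophenyl]propanoate
Product: 7 4-[2,6-bis(benzyloxy)-4-bromophenyl]-2-methylbutan-2-ol, via methyl ketone 6 (not isolated)
Conditions: MeMgBr (3 equiv), THF, 0 °C to rt; sat. aq NH4Cl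
Reagents that add atoms: methylmagnesium bromide, C[Mg]Br
Why: Double Grignard addition to the ester passes through ketone 6, which is more reactive than the ester, and gives the dimethyl carbinol, while the aryl bromide does not exchange with MeMgBr at this temperature.

Step 5
Reactants: 7 4-[2,6-bis(benzyloxy)-4-bromophenyl]-2-methylbutan-2-ol
Product: 8 3,5-bis(benzyloxy)-4-(3-hydroxy-3-methylbutyl)phenol
Conditions: Pd2(dba)3 (2 mol %), t-BuXPhos (8 mol %), KOH (4 equiv), 1,4-dioxane–H2O 1:1, 100 °C, argon; then 1 M HCl to pH 5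
Reagents that add atoms: potassium hydroxide, [K+].[OH-]
Why: Palladium-catalysed hydroxylation of an aryl bromide (Buchwald–Hartwig-type C–O coupling with hydroxide) suits this C–Br bond, which is flanked by two C–H positions, and the benzyl ethers and the tertiary alcohol are inert to hot aqueous KOH.

Step 6
Reactants: 8 3,5-bis(benzyloxy)-4-(3-hydroxy-3-methylbutyl)phenol
Product: 10 4,6-bis(benzyloxy)-2-hydroxy-5-(3-hydroxy-3-methylbutyl)benzaldehyde, via hydroxymethylphenol 9 (not isolated)
Conditions: MgCl2 (anhydrous, 3 equiv), Et3N (6 equiv), (CH2O)n (8 equiv), MeCN, 80 °C; then cold 1 M HCl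
Reagents that add atoms: paraformaldehyde (reacts as formaldehyde), C=O
Why: In the Casnati–Skattebøl ortho-formylation the magnesium phenoxide delivers formaldehyde to the ortho carbon to give 9, which passes hydride to a second formaldehyde (Oppenauer-type), and only one regioisomer can form because the para position is blocked and the two ortho positions are related by symmetry.

Step 7
Reactants: 11 3,4-bis(benzyloxy)benzaldehyde; 12 methyltriphenylphosphonium bromide
Product: 14 1,2-bis(benzyloxy)-4-ethenylbenzene, via methylidenetriphenylphosphorane 13 (not isolated)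
Conditions: 12 (1.3 equiv), KOt-Bu (1.25 equiv), THF, 0 °C; then 11, 0 °C to rt
Reagents that add atoms: methyltriphenylphosphonium bromide (12), C[P+](c1ccccc1)(c1ccccc1)c1ccccc1.[Br-]
Why: Wittig methylenation of an aromatic aldehyde that cannot enolise is reliable under base-only conditions, which spare the acid-sensitive electron-rich styrene (to be used fresh).

Step 8
Reactants: 10 4,6-bis(benzyloxy)-2-hydroxy-5-(3-hydroxy-3-methylbutyl)benzaldehyde; 14 1,2-bis(benzyloxy)-4-ethenylbenzene; 15 trimethyl orthoformate
Product: 18 (2S,4S)-5,7-bis(benzyloxy)-2-[3,4-bis(benzyloxy)phenyl]-6-(3-hydroxy-3-methylbutyl)-4-methoxychromane, via dimethyl acetal 16 (not isolated), via methoxy ortho-quinone methide 17 (not isolated)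
Conditions: 3,3'-bis(2,4,6-triisopropylphenyl)-1,1'-binaphthalene-2,2'-diyl hydrogen phosphate [TRIP] (10 mol %, the enantiomer being chosen for (2S,4S)-18), 15 (2 equiv), 14 (1.5 equiv), 5 Å MS, toluene, 0 °C to rt; Et3N quench
Reagents that add atoms: trimethyl orthoformate (15), COC(OC)OC
Why: Proposed new method: the acid catalyses acetalisation of 10 by 15 to 16 and then expels methanol, giving 17 in its O1-protonated form (a 2-hydroxybenzylic oxocarbenium ion) held to the chiral phosphate by a hydrogen bond and ion pairing; the CH2 terminus of 14 (C3) then attacks C4 while O1 closes on C2, whose positive charge is carried by the 4'-benzyloxy group, in an inverse-electron-demand oxa-Diels–Alder reaction that is concerted but strongly asynchronous. Ring C is thus closed in an intermolecular [4+2] mode, C3–C4 leading and O1–C2 following, with no separate cyclisation step. The closest known reaction types are the racemic acid-promoted union of salicylaldehydes, orthoformates and styrenes to 4-alkoxyflavans, and the chiral phosphoric acid or N-triflylphosphoramide catalysed cycloadditions of styrenes with ortho-quinone methides released from 2-hydroxybenzyl alcohols; what is new is an alkoxy-substituted ortho-quinone methide made from an aldehyde under a chiral acid. C4 is set by the face of 17 that the 3,3'-aryl groups of the bound phosphate leave open, and C2 is set relative to C4 by the endo placement of ring B over the heterodiene (2,4-cis), so the absolute configuration at C2 depends on both catalyst control and endo selectivity. Regiochemistry follows from the polarity of both partners, which puts the aryl-bearing carbon next to O1; chemoselectivity is secured by the weak acid and low temperature (no cationic oligomerisation of 14, no ionisation of the new C4–OMe bond) and by geometry, since the tertiary hydroxyl cannot reach C4 within the molecule and adds only reversibly between molecules. The cis and trans isomers are to be separated and assayed individually before step 9, because isomers formed from the same face of 17 would differ at C2.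

Step 9
Reactants: 18 (2S,4S)-5,7-bis(benzyloxy)-2-[3,4-bis(benzyloxy)phenyl]-6-(3-hydroxy-3-methylbutyl)-4-methoxychromane
Product: 20 (2S)-5,7-bis(benzyloxy)-2-[3,4-bis(benzyloxy)phenyl]-6-(3-hydroxy-3-methylbutyl)-2,3-dihydro-4H-chromen-4-one, via methyl hemiketal 19 (not isolated)
Conditions: DDQ (1.3 equiv), CH2Cl2–pH 7 phosphate buffer 18:1, 0 °C to rt, dark
Reagents that add atoms: water, O
Why: DDQ oxidation of an electron-rich benzylic ether (hydride abstraction) should take the C4–H, since its cation is stabilised by the methoxy oxygen as well as by O1, 5-OBn and 7-OBn and since this hydrogen is pseudo-axial in the 2,4-cis isomer, whereas the C1'' hydrogens lack an α-oxygen and are held out of alignment by the two flanking benzyloxy groups; water then gives 19, which loses methanol, and C2 is untouched.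

Step 10
Reactants: 20 (2S)-5,7-bis(benzyloxy)-2-[3,4-bis(benzyloxy)phenyl]-6-(3-hydroxy-3-methylbutyl)-2,3-dihydro-4H-chromen-4-one
Product: 21 (2S)-2-(3,4-dihydroxyphenyl)-5,7-dihydroxy-6-(3-hydroxy-3-methylbutyl)-2,3-dihydro-4H-chromen-4-one
Conditions: H2 (1 atm), 10 % Pd/C, EtOAc–MeOH 1:1, rt
Reagents that add atoms: none
Why: Heterogeneous hydrogenolysis removes the four aryl benzyl ethers in neutral medium, where the donor-deactivated C4 carbonyl is not reduced, the tertiary alcohol does not cyclise onto the 5- or 7-hydroxyl (an acid process) and C2 does not racemise by retro-oxa-Michael opening (a base process).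

**Compound list**
1 | 4-bromo-2,6-difluorobenzaldehyde | O=Cc1c(F)cc(Br)cc1F | starting material
2 | 2-(benzyloxy)-4-bromo-6-fluorobenzaldehyde (forms in the flask) | O=Cc1c(F)cc(Br)cc1OCc1ccccc1 | intermediate
3 | 2,6-bis(benzyloxy)-4-bromobenzaldehyde | O=Cc1c(OCc2ccccc2)cc(Br)cc1OCc1ccccc1 | intermediate
4 | methyl (2E)-3-[2,6-bis(benzyloxy)-4-bromophenyl]prop-2-enoate | COC(=O)/C=C/c1c(OCc2ccccc2)cc(Br)cc1OCc1ccccc1 | intermediate
5 | methyl 3-[2,6-bis(benzyloxy)-4-bromophenyl]propanoate | COC(=O)CCc1c(OCc2ccccc2)cc(Br)cc1OCc1ccccc1 | intermediate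
6 | 4-[2,6-bis(benzyloxy)-4-bromophenyl]butan-2-one (forms in the flask) | CC(=O)CCc1c(OCc2ccccc2)cc(Br)cc1OCc1ccccc1 | intermediate
7 | 4-[2,6-bis(benzyloxy)-4-bromophenyl]-2-methylbutan-2-ol | CC(C)(O)CCc1c(OCc2ccccc2)cc(Br)cc1OCc1ccccc1 | intermediate
8 | 3,5-bis(benzyloxy)-4-(3-hydroxy-3-methylbutyl)phenol | CC(C)(O)CCc1c(OCc2ccccc2)cc(O)cc1OCc1ccccc1 | intermediate
9 | 3,5-bis(benzyloxy)-2-(hydroxymethyl)-4-(3-hydroxy-3-methylbutyl)phenol (forms in the flask) | CC(C)(O)CCc1c(OCc2ccccc2)cc(O)c(CO)c1OCc1ccccc1 | intermediate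
10 | 4,6-bis(benzyloxy)-2-hydroxy-5-(3-hydroxy-3-methylbutyl)benzaldehyde | CC(C)(O)CCc1c(OCc2ccccc2)cc(O)c(C=O)c1OCc1ccccc1 | intermediate
11 | 3,4-bis(benzyloxy)benzaldehyde | O=Cc1ccc(OCc2ccccc2)c(OCc2ccccc2)c1 | starting material
12 | methyltriphenylphosphonium bromide | C[P+](c1ccccc1)(c1ccccc1)c1ccccc1.[Br-] | starting material
13 | methylidenetriphenylphosphorane (forms in the flask) | C=P(c1ccccc1)(c1ccccc1)c1ccccc1 | intermediate
14 | 1,2-bis(benzyloxy)-4-ethenylbenzene | C=Cc1ccc(OCc2ccccc2)c(OCc2ccccc2)c1 | intermediate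
15 | trimethyl orthoformate | COC(OC)OC | starting material
16 | 3,5-bis(benzyloxy)-2-(dimethoxymethyl)-4-(3-hydroxy-3-methylbutyl)phenol (forms in the flask) | CC(C)(O)CCc1c(OCc2ccccc2)cc(O)c(C(OC)OC)c1OCc1ccccc1 | intermediate
17 | 3,5-bis(benzyloxy)-4-(3-hydroxy-3-methylbutyl)-6-(methoxymethylidene)cyclohexa-2,4-dien-1-one (forms in the flask, reacts O-protonated) | COC=C1C(=O)C=C(OCc2ccccc2)C(CCC(C)(C)O)=C1OCc1ccccc1 | intermediate
18 | (2S,4S)-5,7-bis(benzyloxy)-2-[3,4-bis(benzyloxy)phenyl]-6-(3-hydroxy-3-methylbutyl)-4-methoxychromane (2,4-cis) | CC(C)(O)CCc1c(OCc3ccccc3)cc2c(c1OCc1ccccc1)[C@@H](OC)C[C@@H](c1ccc(OCc3ccccc3)c(OCc3ccccc3)c1)O2 | intermediate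
19 | (2S)-5,7-bis(benzyloxy)-2-[3,4-bis(benzyloxy)phenyl]-6-(3-hydroxy-3-methylbutyl)-4-methoxychroman-4-ol (forms in the flask, C4 undefined) | CC(C)(O)CCc1c(OCc3ccccc3)cc2c(c1OCc1ccccc1)C(O)(OC)C[C@@H](c1ccc(OCc3ccccc3)c(OCc3ccccc3)c1)O2 | intermediate
20 | (2S)-5,7-bis(benzyloxy)-2-[3,4-bis(benzyloxy)phenyl]-6-(3-hydroxy-3-methylbutyl)-2,3-dihydro-4H-chromen-4-one | CC(C)(O)CCc1c(OCc3ccccc3)cc2c(c1OCc1ccccc1)C(=O)C[C@@H](c1ccc(OCc3ccccc3)c(OCc3ccccc3)c1)O2 | intermediate
21 | (2S)-2-(3,4-dihydroxyphenyl)-5,7-dihydroxy-6-(3-hydroxy-3-methylbutyl)-2,3-dihydro-4H-chromen-4-one | CC(C)(O)CCc1c(O)cc2c(c1O)C(=O)C[C@@H](c1ccc(O)c(O)c1)O2 | target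

**Step count**
- Total step count: 10.
- Longest linear sequence: 9 (steps 1–6, 8, 9, 10).

**Steps most likely to fail**

1. Step 8 (Proposed new method).
- **Rate:** the heterodiene is strongly stabilised by the 5- and 7-benzyloxy groups. Cycloaddition may therefore be slower than acid-induced oligomerisation of the styrene, Friedel–Crafts attack of the cation on the free C8 position, O-methylation of the catalyst by the orthoformate, exchange of the tertiary hydroxyl with the orthoformate, or ionisation of the new C4–OMe bond.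
- **Selectivity:** facial selectivity may be poor because only the heterodiene is bound to the catalyst. Endo/exo leakage would lower the enantiomeric purity at C2 once C4 is erased.
- **Fallback:** this uses known chemistry, closing ring C by oxa-Michael addition and securing C2 by kinetic resolution. It sets out from 10 and 11 and comes back at 20.
  - Excess MeMgBr in THF should add to 10 to give 3,5-bis(benzyloxy)-2-(1-hydroxyethyl)-4-(3-hydroxy-3-methylbutyl)phenol F1, which is used crude.
  - MnO2 in CH2Cl2 should oxidise it to 1-[4,6-bis(benzyloxy)-2-hydroxy-5-(3-hydroxy-3-methylbutyl)phenyl]ethan-1-one F2.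
  - Claisen–Schmidt condensation of F2 with 11 (KOH, EtOH) should give (E)-1-[4,6-bis(benzyloxy)-2-hydroxy-5-(3-hydroxy-3-methylbutyl)phenyl]-3-[3,4-bis(benzyloxy)phenyl]prop-2-en-1-one F3.
  - NaOAc in refluxing EtOH should cyclise F3 to racemic 5,7-bis(benzyloxy)-2-[3,4-bis(benzyloxy)phenyl]-6-(3-hydroxy-3-methylbutyl)-2,3-dihydro-4H-chromen-4-one F4.
  - Noyori-type asymmetric transfer hydrogenation, run as a kinetic resolution (RuCl(p-cymene)[(R,R)-TsDPEN], HCO2H–Et3N, EtOAc, rt), should reduce the (2R)-ketone. The product would be (2R,4R)-5,7-bis(benzyloxy)-2-[3,4-bis(benzyloxy)phenyl]-6-(3-hydroxy-3-methylbutyl)chroman-4-ol F5.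
  - The (2S)-ketone 20 should be left behind and is separated by chromatography.

2. Step 9.
- **Site selectivity:** hydride abstraction may compete at C1'' of the side chain or at C2–H, and the latter would also erode the stereocentre.
- **Other failure modes:** benzyl ethers may be lost, and turnover may be slow if the C4–H is pseudo-equatorial (trans isomer).
- **Fallback:** this replaces hydride abstraction by substitution and then alcohol oxidation. It sets out from 18 and comes back at 20.
  - Dilute acid solvolysis (PPTS, THF–H2O, rt, high dilution) should exchange the readily ionised C4 methoxy group for hydroxyl. This gives (2S)-5,7-bis(benzyloxy)-2-[3,4-bis(benzyloxy)phenyl]-6-(3-hydroxy-3-methylbutyl)chroman-4-ol F6 as a C4 epimer mixture.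
  - Dess–Martin periodinane with NaHCO3 in CH2Cl2 should oxidise the secondary benzylic alcohol to 20 without touching the tertiary alcohol, C1'' or C2.

3. Step 3.
- **Failure mode:** turnover at the alkene next to the 2,6-disubstituted ring may be sluggish. Forcing it may cause hydrodebromination or benzyl ether loss.
- **Fallback:** this forms the C1''–C2'' bond by alkylation, so no alkene is ever made. It sets out from 3 and comes back at 5.
  - NaBH4 in MeOH should give [2,6-bis(benzyloxy)-4-bromophenyl]methanol F7.
  - PBr3 in Et2O at 0 °C should give 1,3-bis(benzyloxy)-5-bromo-2-(bromomethyl)benzene F8, which is used crude.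
  - The lithium enolate of methyl acetate (LDA, THF, −78 °C) should be alkylated by F8 to give 5.

**Further compounds**
F1 | step 8 | 3,5-bis(benzyloxy)-2-(1-hydroxyethyl)-4-(3-hydroxy-3-methylbutyl)phenol (racemic) | CC(O)c1c(O)cc(OCc2ccccc2)c(CCC(C)(C)O)c1OCc1ccccc1
F2 | step 8 | 1-[4,6-bis(benzyloxy)-2-hydroxy-5-(3-hydroxy-3-methylbutyl)phenyl]ethan-1-one | CC(=O)c1c(O)cc(OCc2ccccc2)c(CCC(C)(C)O)c1OCc1ccccc1
F3 | step 8 | (E)-1-[4,6-bis(benzyloxy)-2-hydroxy-5-(3-hydroxy-3-methylbutyl)phenyl]-3-[3,4-bis(benzyloxy)phenyl]prop-2-en-1-one | CC(C)(O)CCc1c(OCc2ccccc2)cc(O)c(C(=O)/C=C/c2ccc(OCc3ccccc3)c(OCc3ccccc3)c2)c1OCc1ccccc1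
F4 | step 8 | racemic 5,7-bis(benzyloxy)-2-[3,4-bis(benzyloxy)phenyl]-6-(3-hydroxy-3-methylbutyl)-2,3-dihydro-4H-chromen-4-one | CC(C)(O)CCc1c(OCc3ccccc3)cc2c(c1OCc1ccccc1)C(=O)CC(c1ccc(OCc3ccccc3)c(OCc3ccccc3)c1)O2
F5 | step 8 | (2R,4R)-5,7-bis(benzyloxy)-2-[3,4-bis(benzyloxy)phenyl]-6-(3-hydroxy-3-methylbutyl)chroman-4-ol | CC(C)(O)CCc1c(OCc3ccccc3)cc2c(c1OCc1ccccc1)[C@H](O)C[C@H](c1ccc(OCc3ccccc3)c(OCc3ccccc3)c1)O2
F6 | step 9 | (2S)-5,7-bis(benzyloxy)-2-[3,4-bis(benzyloxy)phenyl]-6-(3-hydroxy-3-methylbutyl)chroman-4-ol (C4 epimers) | CC(C)(O)CCc1c(OCc3ccccc3)cc2c(c1OCc1ccccc1)C(O)C[C@@H](c1ccc(OCc3ccccc3)c(OCc3ccccc3)c1)O2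
F7 | step 3 | [2,6-bis(benzyloxy)-4-bromophenyl]methanol | OCc1c(OCc2ccccc2)cc(Br)cc1OCc1ccccc1
F8 | step 3 | 1,3-bis(benzyloxy)-5-bromo-2-(bromomethyl)benzene | BrCc1c(OCc2ccccc2)cc(Br)cc1OCc1ccccc1
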